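**Plan**

- Retrosynthetic cuts: first the two C–CH2 bonds of the methylene bridge (pyranone C3–CH2 and arene C1'–CH2), then the arene bonds C5'–C6' and C3'–C4' so that the benzene ring falls into two open chains, and in the pyranone the C4–C5 and O1–C2 bonds.
- Enabling feature: the benzene ring carries oxygen on C2', C4' and C6' in a 1,3,5 pattern, the acyl group on C5' and the prenyl CH2 on C3'. An acetal carbon (C6', keeps one OMe), a ketone (C2'), an ester carbonyl (C4'), a β-keto ester α-carbon (C5') and a ketone α'-carbon (C3') give exactly this when joined, already at the aromatic oxidation level, with C1' left as the only free position.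
- Forward order: the benzene ring is built first from a β-keto ester and a β,β-dimethoxy enone, the 4-hydroxy-2-pyranone ring is made separately from pentan-3-one and a malonyl unit, and the two rings are joined last through one CH2 delivered by an iminium salt.
- Stereochemistry: the single stereocentre (R, α to the aryl ketone) is bought with (R)-2-methylbutanoic acid and carried through; no stereocentre is created.

Key step: step 4

Remark on the chemistry: arene carbons are labelled C1' (bridge-bearing), C2' (OH), C3' (prenyl), C4' (OH), C5' (acyl), C6' (OMe). (R)-2-Methylbutanoic acid of high enantiomeric purity, 5-methylhex-4-enoic acid and 1,1-dimethoxyethene are assumed to be purchasable.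

**Route**

Step 1
Reactants: 1 (R)-2-methylbutanoic acid
Product: 4 methyl (R)-4-methyl-3-oxohexanoate, via acyl imidazolide 2 (not isolated), via acylmalonic half ester 3 (not isolated)
Conditions: CDI, THF, rt; then KO2CCH2CO2Me, MgCl2, THF, rt to 45 °C; aq. HCl work-up
Reagents that add atoms: KO2CCH2CO2Me (potassium methyl malonate), COC(=O)CC(=O)[O-].[K+]
Why: C-acylation of the magnesium enolate of a malonate half ester by an acyl imidazolide, followed by decarboxylation (decarboxylative Claisen condensation), is the standard near-neutral homologation of an acid to its β-keto ester, and with no strong base or ketene-forming acid chloride present the α-stereocentre of 1 should pass through unchanged.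

Step 2
Reactants: 5 5-methylhex-4-enoic acid
Product: 6 5-methylhex-4-enoyl chloride
Conditions: (COCl)2, cat. DMF, CH2Cl2, 0 °C to rt; evaporate
Reagents that add atoms: oxalyl chloride, O=C(Cl)C(=O)Cl
Why: DMF-catalysed acid chloride formation with oxalyl chloride gives only gaseous by-products at or below room temperature, and the trisubstituted alkene should tolerate the brief contact with HCl in CH2Cl2.

Step 3
Reactants: 6 5-methylhex-4-enoyl chloride; 7 1,1-dimethoxyethene (2.2 equiv)
Product: 8 1,1-dimethoxy-7-methylocta-1,6-dien-3-one
Conditions: Et2O, 0 °C to rt, no amine base; volatiles removed under vacuum, used without aqueous work-up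
Reagents that add atoms: none
Why: C-acylation of the electron-rich ketene acetal gives a dioxocarbenium ion that loses its α-proton to the second equivalent of 7 (consumed as methyl acetate and chloromethane), the classical acylation of ketene acetals to β,β-dialkoxy enones; all by-products are volatile, so the moisture-sensitive product never meets water.

Step 4
Reactants: 4 methyl (R)-4-methyl-3-oxohexanoate; 8 1,1-dimethoxy-7-methylocta-1,6-dien-3-one
Product: 10 (R)-1-[2,4-dihydroxy-6-methoxy-3-(3-methylbut-2-en-1-yl)phenyl]-2-methylbutan-1-one, via open-chain enolate adduct 9 (not isolated)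
Conditions: NaOMe (3 equiv), dry MeOH, 0 °C to rt, then reflux; AcOH quench at 0 °C
Reagents that add atoms: none
Why: Proposed new method: the sodium enolate of 4 should add through C2 to the acetal carbon of 8 and expel methoxide (addition–elimination, forming C5'–C6'), after which the α'-enolate of the enone ketone in adduct 9 should acylate itself on the ester carbonyl (forming C3'–C4') with loss of a second methoxide, the cyclic triketone tautomerising at once to the phenoxide of 10. The closest known reaction types are the Michael–Claisen synthesis of cyclohexane-1,3-diones from enones and malonates (dimedone synthesis), the aromatic annulations of α-oxo ketene dithioacetals with active-methylene carbanions and the base-mediated Claisen cyclisation of polyketo esters to acylphloroglucinols, but this combination on an O,O-ketene acetal has not been demonstrated. The only ring formed is the benzene ring (four carbons from 8, two from 4), closed by a 6-(enolexo)-exo-trig Claisen acylation, and no stereocentre is created. The step needs C-acylation on the ester to beat aldol closure onto the acyl ketone and O-acylation to a 2-pyranone: in excess NaOMe the α-branched acyl ketone is tied up as the enolate of the doubly activated C5' carbon, any pyranone is reopened by methoxide, and only the Claisen product leaves the equilibria irreversibly as an aromatic phenoxide. Methoxide in methanol makes every acetal and ester exchange degenerate, and the stereocentre is shielded because 4, 9 and 10 are each deprotonated elsewhere (C2, C5', phenol OH) long before the α-CH of the sec-butyl ketone.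

Step 5
Reactants: 11 pentan-3-one
Product: 12 3-(trimethylsilyloxy)pent-2-ene (E/Z mixture)
Conditions: TMSOTf, Et3N, Et2O, 0 °C; distil
Reagents that add atoms: trimethylsilyl trifluoromethanesulfonate, C[Si](C)(C)OS(=O)(=O)C(F)(F)F
Why: Soft enolisation and O-silylation of a symmetrical ketone (silyl enol ether formation) can give only one regioisomer, and the alkene geometry is irrelevant because it is lost in the next step.

Step 6
Reactants: 12 3-(trimethylsilyloxy)pent-2-ene
Product: 14 6-ethyl-4-hydroxy-5-methyl-2H-pyran-2-one, via diketo acid chloride 13 (not isolated)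
Conditions: CH2(COCl)2, Et2O, −20 °C to rt
Reagents that add atoms: malonyl dichloride, O=C(Cl)CC(=O)Cl
Why: C-acylation of a silyl enol ether by malonyl dichloride followed by lactonisation of the enol oxygen onto the second acid chloride is a known one-pot route to 5,6-disubstituted 4-hydroxy-2-pyranones.

Step 7
Reactants: 14 6-ethyl-4-hydroxy-5-methyl-2H-pyran-2-one; 10 (R)-1-[2,4-dihydroxy-6-methoxy-3-(3-methylbut-2-en-1-yl)phenyl]-2-methylbutan-1-one
Product: 17 3-({2,4-dihydroxy-6-methoxy-5-[(2R)-2-methylbutanoyl]-3-(3-methylbut-2-en-1-yl)phenyl}methyl)-6-ethyl-4-hydroxy-5-methyl-2H-pyran-2-one, via pyranone Mannich base 15 (not isolated), via methylidene pyrandione 16 (not isolated)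
Conditions: 14, Me2N=CH2+ I− (1.0 equiv), CH2Cl2, rt until 14 is consumed; then 10 (1.0 equiv), rt to 40 °C
Reagents that add atoms: dimethylmethylideneammonium iodide, C=[N+](C)C.[I-]
Why: Mannich reaction at the nucleophilic C3 of the 4-hydroxy-2-pyranone and loss of dimethylamine gives a 3-methylidene-pyran-2,4-dione that should be trapped in a Michael/Friedel–Crafts-type alkylation by C1' of 10, its only unsubstituted and strongly activated position, which is the established way to methylene-bridged acylphloroglucinol–pyranone dimers; the near-neutral conditions leave the prenyl group, the phenols and the stereocentre untouched.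

**Compound list**

1 | (R)-2-methylbutanoic acid | CC[C@@H](C)C(=O)O | starting material
2 | (R)-1-(1H-imidazol-1-yl)-2-methylbutan-1-one (acyl imidazolide) | CC[C@@H](C)C(=O)n1ccnc1 | intermediate (not isolated)
3 | (4R)-2-(methoxycarbonyl)-4-methyl-3-oxohexanoic acid (acylmalonic half ester, as its magnesium chelate, C2 epimers) | CC[C@@H](C)C(=O)C(C(=O)O)C(=O)OC | intermediate (not isolated)
4 | methyl (R)-4-methyl-3-oxohexanoate | CC[C@@H](C)C(=O)CC(=O)OC | intermediate
5 | 5-methylhex-4-enoic acid | CC(C)=CCCC(=O)O | starting material
6 | 5-methylhex-4-enoyl chloride | CC(C)=CCCC(=O)Cl | intermediate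
7 | 1,1-dimethoxyethene | COC(=C)OC | starting material
8 | 1,1-dimethoxy-7-methylocta-1,6-dien-3-one | COC(OC)=CC(=O)CCC=C(C)C | intermediate
9 | methyl 3-methoxy-9-methyl-2-[(2R)-2-methylbutanoyl]-5-oxodeca-3,8-dienoate (open-chain adduct, present as its sodium enolate) | CC[C@@H](C)C(=O)C(C(=O)OC)C(OC)=CC(=O)CCC=C(C)C | intermediate (not isolated)
10 | (R)-1-[2,4-dihydroxy-6-methoxy-3-(3-methylbut-2-en-1-yl)phenyl]-2-methylbutan-1-one | COc1cc(O)c(CC=C(C)C)c(O)c1C(=O)[C@H](C)CC | intermediate
11 | pentan-3-one | CCC(=O)CC | starting material
12 | 3-(trimethylsilyloxy)pent-2-ene (E/Z mixture) | CC=C(CC)O[Si](C)(C)C | intermediate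
13 | 4-methyl-3,5-dioxoheptanoyl chloride | CCC(=O)C(C)C(=O)CC(=O)Cl | intermediate (not isolated)
14 | 6-ethyl-4-hydroxy-5-methyl-2H-pyran-2-one | CCc1oc(=O)cc(O)c1C | intermediate
15 | 3-[(dimethylamino)methyl]-6-ethyl-4-hydroxy-5-methyl-2H-pyran-2-one | CCc1oc(=O)c(CN(C)C)c(O)c1C | intermediate (not isolated)
16 | 6-ethyl-5-methyl-3-methylidene-2H-pyran-2,4(3H)-dione | CCC1=C(C)C(=O)C(=C)C(=O)O1 | intermediate (not isolated)
17 | 3-({2,4-dihydroxy-6-methoxy-5-[(2R)-2-methylbutanoyl]-3-(3-methylbut-2-en-1-yl)phenyl}methyl)-6-ethyl-4-hydroxy-5-methyl-2H-pyran-2-one | CCc1oc(=O)c(Cc2c(O)c(CC=C(C)C)c(O)c(C(=O)[C@H](C)CC)c2OC)c(O)c1C | target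

**Step count**

Total: 7 steps. Longest linear sequence: 4 steps (5 → 6 → 8 → 10 → 17; steps 2, 3, 4, 7).

**Steps most likely to fail**

1. Step 4 (proposed new method). Ring closure may go through oxygen to a 4-methoxy-2-pyranone that does not reopen, the α'-enolate may close by aldol onto the acyl ketone, or the sequence may stall at the open-chain adduct. Fallback, known chemistry, which buys the arene instead of building it: set out from 1 and convert it with oxalyl chloride into (R)-2-methylbutanoyl chloride F1. Friedel–Crafts acylation of commercial 5-methoxybenzene-1,3-diol with F1 (AlCl3, CH2Cl2/PhNO2, 0 °C to rt) should give (R)-1-(2,4-dihydroxy-6-methoxyphenyl)-2-methylbutan-1-one F2 after separation from the 2,6-dihydroxy-4-methoxy isomer. C-prenylation of F2 with prenyl bromide and DBU in THF, at the carbon between the two hydroxyls, then returns to the route at 10; the C5 and O-prenylated isomers would have to be removed.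

2. Step 3. The chloride-paired dioxocarbenium intermediate may collapse by O-demethylation to the β-keto ester instead of losing a proton, the product may condense further with excess ketene acetal, or it may hydrolyse on handling. Fallback: set out from 5 and convert it (CDI, then MeNHOMe·HCl) into N-methoxy-N,5-dimethylhex-4-enamide F3. Addition of lithium methoxyacetylide (generated from 2-chloro-1,1-dimethoxyethane and LiNEt2 in THF) should give 1-methoxy-7-methyloct-6-en-1-yn-3-one F4. Conjugate addition of methanol (cat. NaOMe, MeOH, 0 °C) returns to the route at 8.

3. Step 7. The methylidene pyrandione may be intercepted by unreacted or retro-Mannich-regenerated pyranone and give the symmetrical methylenebis-pyranone instead of the cross-coupled product. Fallback, with the roles of the partners reversed: set out from 10 and aminomethylate its single free position with Me2N=CH2+ I− (CH2Cl2, rt) to give (R)-1-{5-[(dimethylamino)methyl]-2,4-dihydroxy-6-methoxy-3-(3-methylbut-2-en-1-yl)phenyl}-2-methylbutan-1-one F5, which cannot self-condense because every ring position is substituted. Heating F5 with 14 and Et3N in dioxane at 90 °C should release the ortho-quinone methide F6, which C3 of 14 captures, returning to the route at 17.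

**Further compounds**

F1 | step 4 | (R)-2-methylbutanoyl chloride | CC[C@@H](C)C(=O)Cl
F2 | step 4 | (R)-1-(2,4-dihydroxy-6-methoxyphenyl)-2-methylbutan-1-one | COc1cc(O)cc(O)c1C(=O)[C@H](C)CC
F3 | step 3 | N-methoxy-N,5-dimethylhex-4-enamide | CON(C)C(=O)CCC=C(C)C
F4 | step 3 | 1-methoxy-7-methyloct-6-en-1-yn-3-one | COC#CC(=O)CCC=C(C)C
F5 | step 7 | (R)-1-{5-[(dimethylamino)methyl]-2,4-dihydroxy-6-methoxy-3-(3-methylbut-2-en-1-yl)phenyl}-2-methylbutan-1-one | COc1c(CN(C)C)c(O)c(CC=C(C)C)c(O)c1C(=O)[C@H](C)CC
F6 | step 7 | ortho-quinone methide 5-hydroxy-3-methoxy-2-methylidene-4-[(2R)-2-methylbutanoyl]-6-(3-methylbut-2-en-1-yl)cyclohexa-3,5-dien-1-one | C=C1C(=O)C(CC=C(C)C)=C(O)C(C(=O)[C@H](C)CC)=C1OC
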